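**Retrosynthetic overview** (side-chain atoms are numbered C1–C14 as in the tetradecatetraenyl name; C2 is bonded to the pyranone)
1. C7=C8 is cut by cross-metathesis into vinyl pyranone 14 and dienone 21; 21 comes from (S)-2-methylbutan-1-ol (C11–C14, sets C12) and 2-methylpent-1-en-3-one by aldol condensation.
2. The 2-pyranone is cut to trienal 9 plus methyl 2-methyl-3-oxopentanoate (dianion aldol, oxidation, lactonisation).
3. Trienal 9 is cut at C5–C6 into aminodienal 4 and an (E)-crotyl nucleophile; asymmetric crotylboration with hydrolytic 1,5-carbonyl transposition sets C6.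
4. Aminodienal 4 comes from ring-opening of 3,5-dimethylpyridine (key step): the five ring carbons and both methyls become pyranone C6, C1–C5 and the C4 methyl, with both diene geometries.
5. Rings: the pyridine ring is opened in step 2; the 2-pyranone is the only ring formed (step 6).

Assumption: (E)-but-2-ene, (+)-B-methoxydiisopinocampheylborane, methyl 2-methyl-3-oxopentanoate, 2-methylpent-1-en-3-one and (S)-2-methylbutan-1-ol are taken as commercial. The route has not been run; step 3 is a proposed method.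

**Step 1**
Reactants: 1 3,5-dimethylpyridine
Product: 2 1-(2,4-dinitrophenyl)-3,5-dimethylpyridin-1-ium chloride
Conditions: 1-chloro-2,4-dinitrobenzene (1.05 equiv), acetone, reflux, 24 h; filter the salt
Reagents that add atoms: 1-chloro-2,4-dinitrobenzene, Clc1ccc(cc1[N+](=O)[O-])[N+](=O)[O-]
Why: Zincke salt formation by nucleophilic aromatic substitution of the activated aryl chloride by the pyridine nitrogen; no stereocentre is involved.

**Step 2 (key step)**
Reactants: 2 1-(2,4-dinitrophenyl)-3,5-dimethylpyridin-1-ium chloride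
Product: 4 (2E,4E)-2,4-dimethyl-5-[methyl(phenyl)amino]penta-2,4-dienal, via pentamethinium chloride 3 (not isolated)
Conditions: PhNHMe (2.2 equiv), EtOH, 60 °C; filter off 2,4-dinitroaniline; then 2 M aq NaOH, 0 °C to rt
Reagents that add atoms: N-methylaniline, CNc1ccccc1; sodium hydroxide, [Na+].[OH-]
Why: Zincke ring-opening (dearomatisation): the amine adds at C2 of the N-arylpyridinium, electrocyclic opening and amine exchange expel 2,4-dinitroaniline to give symmetric salt 3, and hydroxide hydrolysis of one terminus gives the push–pull aminodienal in its thermodynamic (2E,4E) form.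

**Step 3**
Reactants: 4 (2E,4E)-2,4-dimethyl-5-[methyl(phenyl)amino]penta-2,4-dienal; 5 (E)-but-2-ene
Product: 9 (2E,4E,6R)-2,4,6-trimethylocta-2,4,7-trienal, via (E)-crotylpotassium 6 (not isolated), via (E)-crotyldiisopinocampheylborane 7 (not isolated), via borinate adduct 8 (not isolated)
Conditions: 5, KOtBu, n-BuLi, THF, −78 to −45 °C; (+)-Ipc2BOMe [from (−)-α-pinene], −78 °C; BF3·OEt2 (1.0 equiv); then 4, −78 °C, 6 h; aq AcOH/NaOAc (pH 5), 0 °C to rt
Reagents that add atoms: water, O
Why: Proposed new method: Brown crotylboration applied to a Zincke aldehyde, in which the Lewis-basic formyl oxygen of 4 binds borane 7 and the (E)-crotyl group is delivered through the closed chair transition state to the Re face (anti adduct 8, methyl-bearing carbon R), after which mild acid ionises the C–O bond with push from the anilino nitrogen and hydrolyses the dienyl iminium, erasing the carbinol centre and leaving the (E,E)-dienal; the closest known reactions are Brown crotylboration of enals and addition of organolithium reagents to 5-aminopenta-2,4-dienals followed by acid hydrolysis to 2,4-dienals.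

**Step 4**
Reactants: 9 (2E,4E,6R)-2,4,6-trimethylocta-2,4,7-trienal; 10 methyl 2-methyl-3-oxopentanoate
Product: 12 methyl (6E,8E,10R)-5-hydroxy-2,4,6,8,10-pentamethyl-3-oxododeca-6,8,11-trienoate (diastereomer mixture at C2/C4/C5), via dilithium dianion 11 (not isolated)
Conditions: 10 (1.05 equiv), LiN(iPr)2 (2.1 equiv), THF, −78 to 0 °C; then 9, −78 °C, 1 h; AcOH
Reagents that add atoms: none
Why: Weiler-type dianion aldol in which the γ-carbon of the β-keto ester dianion adds 1,2 to the dienal at −78 °C; the new centres at C2, C4 and C5 are removed in steps 5 and 6.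

**Step 5**
Reactants: 12 methyl (6E,8E,10R)-5-hydroxy-2,4,6,8,10-pentamethyl-3-oxododeca-6,8,11-trienoate
Product: 13 methyl (6E,8E,10R)-2,4,6,8,10-pentamethyl-3,5-dioxododeca-6,8,11-trienoate
Conditions: Dess–Martin periodinane (1.3 equiv), CH2Cl2, 0 °C to rt
Reagents that add atoms: none
Why: Dess–Martin oxidation of the dienylic secondary alcohol under neutral conditions that do not touch the doubly allylic stereocentre.

**Step 6**
Reactants: 13 methyl (6E,8E,10R)-2,4,6,8,10-pentamethyl-3,5-dioxododeca-6,8,11-trienoate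
Product: 14 4-hydroxy-3,5-dimethyl-6-[(2E,4E,6R)-4,6-dimethylocta-2,4,7-trien-2-yl]-2H-pyran-2-one
Conditions: DBU (2 equiv), toluene, rt, 12 h; 1 M HCl wash
Reagents that add atoms: none
Why: Base-mediated lactonisation of the 5-enol oxygen onto the methyl ester closes the 4-hydroxy-2-pyranone, and the acidic tricarbonyl enolate buffers DBU so the doubly allylic C–H is not removed.

**Step 7**
Reactants: 15 (S)-2-methylbutan-1-ol
Product: 16 (S)-2-methylbutanal
Conditions: TEMPO (1 mol %), KBr (10 mol %), aq NaOCl (1.1 equiv, pH 9.5), CH2Cl2/H2O, 0 °C; distil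
Reagents that add atoms: none
Why: Anelli oxoammonium oxidation gives the α-branched aldehyde without epimerisation at 0 °C; the stereocentre comes from the chiral pool.

**Step 8**
Reactants: 16 (S)-2-methylbutanal; 17 2-methylpent-1-en-3-one
Product: 19 (6S)-5-hydroxy-2,4,6-trimethyloct-1-en-3-one (diastereomer mixture at C4/C5), via lithium dienolate 18 (not isolated)
Conditions: LiN(iPr)2 (1.05 equiv), THF, −78 °C, slow addition of 17; then 16, −78 °C, 30 min; AcOH
Reagents that add atoms: none
Why: Kinetic α′-deprotonation gives the cross-conjugated lithium enolate, whose aldol addition at −78 °C is faster than epimerisation of the aldehyde; the new centres are removed in step 9.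

**Step 9**
Reactants: 19 (6S)-5-hydroxy-2,4,6-trimethyloct-1-en-3-one
Product: 21 (4E,6S)-2,4,6-trimethylocta-1,4-dien-3-one, via mesylate 20 (not isolated)
Conditions: MsCl (1.5 equiv), Et3N (3 equiv), CH2Cl2, 0 °C; then DBU (2 equiv), rt
Reagents that add atoms: none
Why: Mesylation followed by E1cB elimination gives the trisubstituted enone as the favoured E isomer (carbonyl trans to the sec-butyl group) without touching the γ stereocentre.

**Step 10**
Reactants: 14 4-hydroxy-3,5-dimethyl-6-[(2E,4E,6R)-4,6-dimethylocta-2,4,7-trien-2-yl]-2H-pyran-2-one; 21 (4E,6S)-2,4,6-trimethylocta-1,4-dien-3-one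
Product: 22 4-hydroxy-3,5-dimethyl-6-[(2E,4E,6S,7E,10E,12S)-4,6,8,10,12-pentamethyl-9-oxotetradeca-2,4,7,10-tetraen-2-yl]-2H-pyran-2-one
Conditions: 21 (3 equiv), second-generation Hoveyda–Grubbs catalyst RuCl2(H2IMes)(=CH-C6H4-2-OiPr) (10 mol %), 1,4-benzoquinone (10 mol %), CH2Cl2, 40 °C, 24 h
Reagents that add atoms: none
Why: Olefin cross-metathesis between the only monosubstituted alkene of 14 and the 1,1-disubstituted enone alkene of 21 (used in excess, does not homodimerise) gives the trisubstituted enone as the favoured E isomer, with the trisubstituted alkenes and both stereocentres untouched and benzoquinone suppressing alkene migration.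

**Compound list**
1 | 3,5-dimethylpyridine | Cc1cncc(C)c1 | starting material
2 | 1-(2,4-dinitrophenyl)-3,5-dimethylpyridin-1-ium chloride | Cc1cc(C)c[n+](c1)-c1ccc(cc1[N+](=O)[O-])[N+](=O)[O-].[Cl-] | intermediate
3 | N-methyl-N-[(2E,4E)-2,4-dimethyl-5-[methyl(phenyl)amino]penta-2,4-dien-1-ylidene]anilinium chloride (pentamethinium chloride) | CN(c1ccccc1)/C=C(C)/C=C(\C)C=[N+](C)c1ccccc1.[Cl-] | intermediate
4 | (2E,4E)-2,4-dimethyl-5-[methyl(phenyl)amino]penta-2,4-dienal | CN(c1ccccc1)/C=C(C)/C=C(\C)C=O | intermediate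
5 | (E)-but-2-ene | C/C=C/C | starting material
6 | (E)-but-2-en-1-ylpotassium ((E)-crotylpotassium) | C/C=C/[CH2-].[K+] | intermediate
7 | (E)-but-2-en-1-ylbis[(1S,2R,3S,5S)-2,6,6-trimethylbicyclo[3.1.1]heptan-3-yl]borane | C/C=C/CB([C@H]1C[C@H]2C[C@@H]([C@@H]1C)C2(C)C)[C@H]1C[C@H]2C[C@@H]([C@@H]1C)C2(C)C | intermediate
8 | (1E,3E,5R,6R)-2,4,6-trimethyl-1-[methyl(phenyl)amino]octa-1,3,7-trien-5-yl bis(isopinocampheyl)borinate (anti adduct) | CN(c1ccccc1)/C=C(C)/C=C(\C)[C@H](OB([C@H]1C[C@H]2C[C@@H]([C@@H]1C)C2(C)C)[C@H]1C[C@H]2C[C@@H]([C@@H]1C)C2(C)C)[C@H](C)C=C | intermediate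
9 | (2E,4E,6R)-2,4,6-trimethylocta-2,4,7-trienal | C=C[C@@H](C)/C=C(C)/C=C(\C)C=O | intermediate
10 | methyl 2-methyl-3-oxopentanoate (racemic) | CCC(=O)C(C)C(=O)OC | starting material
11 | dilithium 1-methoxy-2-methylpenta-1,3-diene-1,3-bis(olate) (dianion of 10) | COC([O-])=C(C)C([O-])=CC.[Li+].[Li+] | intermediate
12 | methyl (6E,8E,10R)-5-hydroxy-2,4,6,8,10-pentamethyl-3-oxododeca-6,8,11-trienoate | C=C[C@@H](C)/C=C(C)/C=C(\C)C(O)C(C)C(=O)C(C)C(=O)OC | intermediate
13 | methyl (6E,8E,10R)-2,4,6,8,10-pentamethyl-3,5-dioxododeca-6,8,11-trienoate | C=C[C@@H](C)/C=C(C)/C=C(\C)C(=O)C(C)C(=O)C(C)C(=O)OC | intermediate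
14 | 4-hydroxy-3,5-dimethyl-6-[(2E,4E,6R)-4,6-dimethylocta-2,4,7-trien-2-yl]-2H-pyran-2-one | C=C[C@@H](C)/C=C(C)/C=C(\C)c1oc(=O)c(C)c(O)c1C | intermediate
15 | (S)-2-methylbutan-1-ol | CC[C@H](C)CO | starting material
16 | (S)-2-methylbutanal | CC[C@H](C)C=O | intermediate
17 | 2-methylpent-1-en-3-one | CCC(=O)C(C)=C | starting material
18 | lithium 2-methylpenta-1,3-dien-3-olate | CC=C([O-])C(C)=C.[Li+] | intermediate
19 | (6S)-5-hydroxy-2,4,6-trimethyloct-1-en-3-one | CC[C@H](C)C(O)C(C)C(=O)C(C)=C | intermediate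
20 | (6S)-2,4,6-trimethyl-3-oxooct-1-en-5-yl methanesulfonate | CC[C@H](C)C(OS(C)(=O)=O)C(C)C(=O)C(C)=C | intermediate
21 | (4E,6S)-2,4,6-trimethylocta-1,4-dien-3-one | CC[C@H](C)/C=C(\C)C(=O)C(C)=C | intermediate
22 | 4-hydroxy-3,5-dimethyl-6-[(2E,4E,6S,7E,10E,12S)-4,6,8,10,12-pentamethyl-9-oxotetradeca-2,4,7,10-tetraen-2-yl]-2H-pyran-2-one | CC[C@H](C)/C=C(\C)C(=O)/C(C)=C/[C@@H](C)/C=C(C)/C=C(\C)c1oc(=O)c(C)c(O)c1C | target

**Totals**
Total step count: 10. Longest linear sequence: 7 (steps 1–6 and 10); side branch: steps 7–9.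

**Three steps most likely to fail**

Step 3. The vinylogous formamide carbonyl of 4 may be too weak an electrophile for the crotylborane at −78 °C, and the dienyl iminium formed on work-up could lose the doubly allylic proton and racemise C6. The fallback sets out from 4 and comes back at 9, taking the stereocentre from the chiral pool instead of from a chiral borane. Compound 4 is treated with the allenylzinc reagent generated from (S)-but-3-yn-2-yl methanesulfonate F1 (from commercial (S)-but-3-yn-2-ol, MsCl, Et3N) with Pd(OAc)2 (5 mol %), PPh3 and Et2Zn in THF at −20 °C. This is a Marshall propargylation: anti SN2′ oxidative addition of zerovalent palladium, transmetallation to zinc and syn SE2′ addition fix the methyl-bearing carbon. The same buffered hydrolysis gives (2E,4E,6S)-2,4,6-trimethyloct-2,4-dien-7-ynal F2. Semihydrogenation of the terminal alkyne (H2, Pd on CaCO3 poisoned with Pb(OAc)2, quinoline, EtOAc) returns to 9.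

Step 10. The free hydroxypyranone or the pyranone-conjugated diene may interfere with the ruthenium carbene, or conversion may stall with the branched alkene. The fallback sets out from 9 (with 21) and comes back at 22, moving the metathesis ahead of heterocycle formation. Trienal 9 and 21 under the step 10 catalyst give (2E,4E,6S,7E,10E,12S)-2,4,6,8,10,12-hexamethyl-9-oxotetradeca-2,4,7,10-tetraenal F3. Dianion 11 adds at −78 °C to the formyl group, which is far more electrophilic than the doubly α-substituted dienone, to give methyl (6E,8E,10S,11E,14E,16S)-5-hydroxy-2,4,6,8,10,12,14,16-octamethyl-3,13-dioxooctadeca-6,8,11,14-tetraenoate F4. Dess–Martin oxidation gives methyl (6E,8E,10S,11E,14E,16S)-2,4,6,8,10,12,14,16-octamethyl-3,5,13-trioxooctadeca-6,8,11,14-tetraenoate F5, and DBU lactonisation as in step 6 gives 22. This does not help if the hindered dienone 21 itself is the unreactive partner.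

Step 2. Both ring positions next to nitrogen are flanked by methyl groups, so attack of the weakly nucleophilic N-methylaniline on 2 may be slow. The fallback sets out from 1 and comes back at 4, changing both the activating group and the ring-opening nucleophile. Compound 1 with SO3 (dioxane complex, CH2Cl2, 0 °C) gives 3,5-dimethylpyridinium-1-sulfonate F6. Cold aqueous KOH (−20 °C) opens the ring with hydroxide to potassium (1E,3E)-2,4-dimethyl-5-oxopenta-1,3-dien-1-olate F7. Condensation of F7 with N-methylanilinium chloride in MeOH at rt gives 4.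

**Further compounds**
F1 | step 3 | (S)-but-3-yn-2-yl methanesulfonate | C#C[C@H](C)OS(C)(=O)=O
F2 | step 3 | (2E,4E,6S)-2,4,6-trimethyloct-2,4-dien-7-ynal | C#C[C@@H](C)/C=C(C)/C=C(\C)C=O
F3 | step 10 | (2E,4E,6S,7E,10E,12S)-2,4,6,8,10,12-hexamethyl-9-oxotetradeca-2,4,7,10-tetraenal | CC[C@H](C)/C=C(\C)C(=O)/C(C)=C/[C@@H](C)/C=C(C)/C=C(\C)C=O
F4 | step 10 | methyl (6E,8E,10S,11E,14E,16S)-5-hydroxy-2,4,6,8,10,12,14,16-octamethyl-3,13-dioxooctadeca-6,8,11,14-tetraenoate | CC[C@H](C)/C=C(\C)C(=O)/C(C)=C/[C@@H](C)/C=C(C)/C=C(\C)C(O)C(C)C(=O)C(C)C(=O)OC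
F5 | step 10 | methyl (6E,8E,10S,11E,14E,16S)-2,4,6,8,10,12,14,16-octamethyl-3,5,13-trioxooctadeca-6,8,11,14-tetraenoate | CC[C@H](C)/C=C(\C)C(=O)/C(C)=C/[C@@H](C)/C=C(C)/C=C(\C)C(=O)C(C)C(=O)C(C)C(=O)OC
F6 | step 2 | 3,5-dimethylpyridinium-1-sulfonate | Cc1cc(C)c[n+](c1)S(=O)(=O)[O-]
F7 | step 2 | potassium (1E,3E)-2,4-dimethyl-5-oxopenta-1,3-dien-1-olate | [K+].[O-]/C=C(C)/C=C(\C)C=O
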